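**Plan**
- Cuts: all benzyl-type ethers come off last. Flavan F (on C8 of the benzotropolone) is cut at O1–C2 and its C2–H is traced back to a ketone. The tropolone ring is cut at C6–C7, C8–C9 and C6–O into an ortho-formyl aryl diazoketone carrying flavan G (on C1, with the 3-gallate) and a terminal ynone carrying C2–C4 and ring A of flavan F. Flavan G is cut at O1–C2, at C2–aryl and at the two carbon substituents of its ring B.
- Feature used: with the benzotropolone numbered C1–C9a (C5 ketone, C6 hydroxyl), ring C4a–C5–C6–C7–C8–C9–C9a is the ring-opened, aromatised form of a benzo-fused 8-oxabicyclo[3.2.1]octadienone whose oxygen bridges C6 and C9. C6–O–C9 is then a cyclic carbonyl ylide and C7–C8 an alkyne.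
- Forward order: one (R)-α-alkoxy Weinreb amide (ring A plus C2–C4) serves both flavans. The pyran ring of flavan G is closed first, then ring B is carboxylated and the gallate, diazoketone and aldehyde are installed. The oxygen-bridged seven-membered ring follows, then its opening to the tropolone, the pyran ring of flavan F, and hydrogenolysis.
- Stereochemistry: C3 of both flavans comes from methyl (R)-glycidate. Each C2 is set by chelation-controlled Zn(BH4)2 reduction (anti) followed by Mitsunobu ring closure with inversion (2,3-cis, 2R,3R). The two bridgeheads made in the cycloaddition are erased on ring opening.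

Key step: step 25

Assumption: 3,5-bis(benzyloxy)phenol and 3,4,5-tris(benzyloxy)benzoic acid are bought as the benzyl ethers of phloroglucinol and gallic acid. The cycloadduct is carried on as the mixture of its two bridge diastereomers (one is drawn), because the following step removes both bridgehead stereocentres.

**Ring A chain, shared Weinreb amide and ynone (steps 1–7)**

Step 1
Reactants: 1 3,5-bis(benzyloxy)phenol
Product: 2 1,3-bis(benzyloxy)-5-(methoxymethoxy)benzene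
Conditions: MOMCl, i-Pr2NEt, CH2Cl2, 0 °C to rt
Reagents that add atoms: chloromethyl methyl ether, COCCl
Why: O-alkylation of the phenol with an alkoxymethyl chloride (acetal protection) installs the group that directs the metalation of step 2.

Step 2
Reactants: 2 1,3-bis(benzyloxy)-5-(methoxymethoxy)benzene; 3 methyl (R)-glycidate
Product: 6 methyl (2R)-3-[2,4-bis(benzyloxy)-6-(methoxymethoxy)phenyl]-2-hydroxypropanoate, via aryllithium 4 (not isolated), via arylmagnesium bromide 5 (not isolated)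
Conditions: n-BuLi, THF, 0 °C; MgBr2·OEt2, −20 °C; CuI (10 mol %), 3, −40 to −10 °C; NH4Cl (aq)
Reagents that add atoms: none
Why: Directed ortho-metalation should occur between the coordinating methoxymethoxy group and a benzyloxy group, and the copper-catalysed Grignard opening of the glycidate is an SN2 attack at the unsubstituted epoxide carbon, so the (R) centre of 3 is carried over untouched as C3 of both flavans.

Step 3
Reactants: 6 methyl (2R)-3-[2,4-bis(benzyloxy)-6-(methoxymethoxy)phenyl]-2-hydroxypropanoate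
Product: 8 (3R)-5,7-bis(benzyloxy)-3-hydroxychroman-2-one, via phenol ester 7 (not isolated)
Conditions: HCl (3 M in MeOH), 45 °C; then TsOH·H2O (cat.), toluene, 90 °C
Reagents that add atoms: none
Why: Acid methanolysis of the aryl methoxymethyl acetal frees the ortho phenol, which lactonises onto the ester (acid-catalysed transesterification, six-membered ring), so the phenol is masked and only the secondary hydroxyl stays free; an aryl regioisomer from metalation between the two benzyloxy groups could not lactonise and would be removed here.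

Step 4
Reactants: 8 (3R)-5,7-bis(benzyloxy)-3-hydroxychroman-2-one
Product: 9 (3R)-5,7-bis(benzyloxy)-3-[(benzyloxy)methoxy]chroman-2-one
Conditions: BOMCl, i-Pr2NEt, Bu4NI (cat.), CH2Cl2, rt
Reagents that add atoms: benzyl chloromethyl ether, ClCOCc1ccccc1
Why: Alkoxymethylation of the secondary alcohol under weakly basic conditions gives a chelating acetal that needs no benzyl cation (which ring A would trap) and that falls in the final hydrogenolysis.

Step 5
Reactants: 9 (3R)-5,7-bis(benzyloxy)-3-[(benzyloxy)methoxy]chroman-2-one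
Product: 10 (2R)-3-[2,4-bis(benzyloxy)-6-hydroxyphenyl]-2-[(benzyloxy)methoxy]-N-methoxy-N-methylpropanamide
Conditions: MeNHOMe·HCl, i-PrMgCl, THF, −20 to 0 °C
Reagents that add atoms: N,O-dimethylhydroxylamine hydrochloride, CNOC.Cl
Why: The magnesium amide opens the aryl lactone by acyl substitution with phenoxide as leaving group (Weinreb amide formation) and thereby frees the ring A phenol.

Step 6
Reactants: 10 (2R)-3-[2,4-bis(benzyloxy)-6-hydroxyphenyl]-2-[(benzyloxy)methoxy]-N-methoxy-N-methylpropanamide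
Product: 11 (2R)-3-[2,4-bis(benzyloxy)-6-(tert-butyldimethylsilyloxy)phenyl]-2-[(benzyloxy)methoxy]-N-methoxy-N-methylpropanamide
Conditions: TBSCl, imidazole, DMF, rt
Reagents that add atoms: tert-butyldimethylsilyl chloride, CC(C)(C)[Si](C)(C)Cl
Why: Silylation of the phenol gives an aryl silyl ether that survives organometallics, the rhodium step and mild acid and can later be removed with fluoride beside benzyl ethers.

Step 7
Reactants: 11 (2R)-3-[2,4-bis(benzyloxy)-6-(tert-butyldimethylsilyloxy)phenyl]-2-[(benzyloxy)methoxy]-N-methoxy-N-methylpropanamide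
Product: 12 (4R)-5-[2,4-bis(benzyloxy)-6-(tert-butyldimethylsilyloxy)phenyl]-4-[(benzyloxy)methoxy]pent-1-yn-3-one
Conditions: HC≡CMgBr, THF, 0 °C; poured into cold 1 M HCl
Reagents that add atoms: ethynylmagnesium bromide, C#C[Mg]Br
Why: Weinreb ketone synthesis, in which the chelated tetrahedral intermediate prevents over-addition and the acidic quench keeps the liberated amine from adding to the ynone; the α-stereocentre is not touched.

**Ring B of flavan G (steps 8–13)**

Step 8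
Reactants: 13 3,4-dihydroxybenzaldehyde
Product: 14 4-(benzyloxy)-3-hydroxybenzaldehyde
Conditions: BnBr (1 equiv), NaHCO3, NaI (cat.), DMF, 40 °C
Reagents that add atoms: benzyl bromide, BrCc1ccccc1
Why: Williamson etherification with a weak base alkylates only the more acidic 4-hydroxyl (para to the aldehyde).

Step 9
Reactants: 14 4-(benzyloxy)-3-hydroxybenzaldehyde
Product: 15 4-(benzyloxy)-2-bromo-3-hydroxybenzaldehyde
Conditions: Br2, NaOAc, AcOH, rt
Reagents that add atoms: bromine, BrBr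
Why: Electrophilic aromatic bromination of 3-hydroxy-4-alkoxybenzaldehydes occurs ortho to the free phenol at the position between hydroxyl and formyl group, which is the future C4a.

Step 10
Reactants: 15 4-(benzyloxy)-2-bromo-3-hydroxybenzaldehyde
Product: 16 4-(benzyloxy)-2-bromo-3-hydroxy-6-iodobenzaldehyde
Conditions: N-iodosuccinimide, TsOH (cat.), MeCN, rt
Reagents that add atoms: N-iodosuccinimide, O=C1CCC(=O)N1I
Why: Electrophilic iodination goes para to the phenol, the only position left that the hydroxyl activates, and so marks the future C1 with the more reactive halogen.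

Step 11
Reactants: 16 4-(benzyloxy)-2-bromo-3-hydroxy-6-iodobenzaldehyde
Product: 17 3,4-bis(benzyloxy)-2-bromo-6-iodobenzaldehyde
Conditions: BnBr, K2CO3, DMF, rt
Reagents that add atoms: benzyl bromide, BrCc1ccccc1
Why: Williamson etherification of the remaining phenol.

Step 12
Reactants: 17 3,4-bis(benzyloxy)-2-bromo-6-iodobenzaldehyde
Product: 18 [3,4-bis(benzyloxy)-2-bromo-6-iodophenyl]methanol
Conditions: NaBH4, MeOH/THF, 0 °C
Reagents that add atoms: none
Why: Borohydride reduction takes the aldehyde (future C9) to the alcohol level so that it can pass the organometallic steps.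

Step 13
Reactants: 18 [3,4-bis(benzyloxy)-2-bromo-6-iodophenyl]methanol
Product: 19 {[3,4-bis(benzyloxy)-2-bromo-6-iodobenzyl]oxy}triisopropylsilane
Conditions: TIPSOTf, 2,6-lutidine, CH2Cl2, 0 °C
Reagents that add atoms: triisopropylsilyl trifluoromethanesulfonate, CC(C)[Si](OS(=O)(=O)C(F)(F)F)(C(C)C)C(C)C
Why: Silylation with the reactive triflate overcomes the two ortho halogens, and the bulky silyl group is the one least prone to migrate to a neighbouring aryl anion.

**Flavan G, gallate, diazoketone and aldehyde (steps 14–24)**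

Step 14
Reactants: 19 {[3,4-bis(benzyloxy)-2-bromo-6-iodobenzyl]oxy}triisopropylsilane; 11 (2R)-3-[2,4-bis(benzyloxy)-6-(tert-butyldimethylsilyloxy)phenyl]-2-[(benzyloxy)methoxy]-N-methoxy-N-methylpropanamide
Product: 21 (2R)-3-[2,4-bis(benzyloxy)-6-(tert-butyldimethylsilyloxy)phenyl]-1-[4,5-bis(benzyloxy)-3-bromo-2-{[(triisopropylsilyl)oxy]methyl}phenyl]-2-[(benzyloxy)methoxy]propan-1-one, via arylmagnesium chloride 20 (not isolated)
Conditions: 19, i-PrMgCl·LiCl, THF, −20 °C; then 11, −20 °C to rt; NH4Cl (aq)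
Reagents that add atoms: none
Why: Iodine–magnesium exchange is selective for the aryl iodide over the bromide, and the aryl Grignard adds once to the amide because the magnesium chelate lasts until work-up (Weinreb ketone synthesis).

Step 15
Reactants: 21 the aryl ketone of step 14
Product: 22 (1S,2R)-3-[2,4-bis(benzyloxy)-6-(tert-butyldimethylsilyloxy)phenyl]-1-[4,5-bis(benzyloxy)-3-bromo-2-{[(triisopropylsilyl)oxy]methyl}phenyl]-2-[(benzyloxy)methoxy]propan-1-ol
Conditions: Zn(BH4)2, Et2O/CH2Cl2, −30 to 0 °C; NH4Cl (aq)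
Reagents that add atoms: none
Why: Chelation-controlled (Cram-chelate) reduction, in which zinc bridges the ketone and the α-alkoxymethoxy oxygen and hydride attacks from the face of the α-hydrogen, should give the anti (1S,2R) alcohol.

Step 16
Reactants: 22 the anti alcohol of step 15
Product: 23 (1S,2R)-3-[2,4-bis(benzyloxy)-6-hydroxyphenyl]-1-[4,5-bis(benzyloxy)-3-bromo-2-{[(triisopropylsilyl)oxy]methyl}phenyl]-2-[(benzyloxy)methoxy]propan-1-ol
Conditions: TBAF, AcOH, THF, 0 °C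
Reagents that add atoms: none
Why: Buffered fluoride cleaves the aryl silyl ether far faster than the hindered primary triisopropylsilyl ether (selective desilylation).

Step 17
Reactants: 23 the phenol of step 16
Product: 24 (2R,3R)-5,7-bis(benzyloxy)-3-[(benzyloxy)methoxy]-2-[4,5-bis(benzyloxy)-3-bromo-2-{[(triisopropylsilyl)oxy]methyl}phenyl]chromane
Conditions: PPh3, DIAD, THF, 0 °C to rt
Reagents that add atoms: none
Why: Intramolecular Mitsunobu etherification, in which the phenoxide displaces the oxyphosphonium group from the rear, inverts the carbinol to (2R) and so closes the pyran ring 2,3-cis.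

Step 18
Reactants: 24 the flavan bromide of step 17
Product: 26 allyl 2,3-bis(benzyloxy)-5-{(2R,3R)-5,7-bis(benzyloxy)-3-[(benzyloxy)methoxy]chroman-2-yl}-6-{[(triisopropylsilyl)oxy]methyl}benzoate, via aryllithium 25 (not isolated)
Conditions: t-BuLi (2 equiv), Et2O, −78 °C; then allyl chloroformate, −78 to −40 °C
Reagents that add atoms: allyl chloroformate, C=CCOC(=O)Cl
Why: Bromine–lithium exchange is faster than any deprotonation at −78 °C, the ether solvent disfavours silyl migration from the neighbouring silyloxymethyl group, and acylation of the aryllithium by the chloroformate puts the future C5 carbon in place as an ester that is cleavable under neutral conditions.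

Step 19
Reactants: 26 the allyl ester of step 18
Product: 27 allyl 2,3-bis(benzyloxy)-5-[(2R,3R)-5,7-bis(benzyloxy)-3-hydroxychroman-2-yl]-6-{[(triisopropylsilyl)oxy]methyl}benzoate
Conditions: Me2BBr, CH2Cl2, −78 °C; then NaHCO3 (aq), THF
Reagents that add atoms: none
Why: Boron-bromide cleavage of a formaldehyde acetal (boron on the acetal oxygen, bromide attack at the O–CH2–O carbon) frees the secondary alcohol at a temperature where aryl benzyl ethers, the silyl ether, the ester and the pyran ring are inert, and it avoids quinone oxidants that could attack C4 of the electron-rich flavan.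

Step 20
Reactants: 27 the flavan-3-ol of step 19; 28 3,4,5-tris(benzyloxy)benzoic acid
Product: 29 (2R,3R)-2-[3-(allyloxycarbonyl)-4,5-bis(benzyloxy)-2-{[(triisopropylsilyl)oxy]methyl}phenyl]-5,7-bis(benzyloxy)chroman-3-yl 3,4,5-tris(benzyloxy)benzoate
Conditions: DCC, DMAP, CH2Cl2, rt
Reagents that add atoms: none
Why: Steglich esterification acylates the axial 3-hydroxyl with retention at C3, as is routine for 3-O-galloyl catechins.

Step 21
Reactants: 29 the gallate of step 20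
Product: 30 2,3-bis(benzyloxy)-5-[(2R,3R)-5,7-bis(benzyloxy)-3-{[3,4,5-tris(benzyloxy)benzoyl]oxy}chroman-2-yl]-6-{[(triisopropylsilyl)oxy]methyl}benzoic acid
Conditions: Pd(PPh3)4 (5 mol %), morpholine, THF, rt
Reagents that add atoms: none
Why: Zerovalent palladium ionises the allyl ester to a π-allyl complex that morpholine captures (Tsuji–Trost deallylation), which frees the hindered acid without touching the gallate ester.

Step 22
Reactants: 30 the benzoic acid of step 21
Product: 32 (2R,3R)-5,7-bis(benzyloxy)-2-[4,5-bis(benzyloxy)-3-(2-diazoacetyl)-2-{[(triisopropylsilyl)oxy]methyl}phenyl]chroman-3-yl 3,4,5-tris(benzyloxy)benzoate, via acid chloride 31 (not isolated)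
Conditions: 1-chloro-N,N,2-trimethylprop-1-en-1-amine, CH2Cl2, 0 °C; then CH2N2, Et3N, Et2O, 0 °C
Reagents that add atoms: diazomethane, C=[N+]=[N-]
Why: The α-chloroenamine forms the acid chloride without HCl (so the neighbouring silyl ether does not close to a phthalide), and acylation of diazomethane with Et3N as acid scavenger gives the diazoketone (Arndt–Eistert-type diazoketone synthesis).

Step 23
Reactants: 32 the silyl-protected diazoketone of step 22
Product: 33 (2R,3R)-5,7-bis(benzyloxy)-2-[4,5-bis(benzyloxy)-3-(2-diazoacetyl)-2-(hydroxymethyl)phenyl]chroman-3-yl 3,4,5-tris(benzyloxy)benzoate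
Conditions: TBAF, AcOH, THF, 0 °C to rt
Reagents that add atoms: none
Why: Fluoride desilylation buffered with acetic acid is mild enough for the aryl diazoketone and the gallate ester.

Step 24
Reactants: 33 the hydroxymethyl diazoketone of step 23
Product: 34 (2R,3R)-5,7-bis(benzyloxy)-2-[4,5-bis(benzyloxy)-3-(2-diazoacetyl)-2-formylphenyl]chroman-3-yl 3,4,5-tris(benzyloxy)benzoate
Conditions: MnO2 (excess), CH2Cl2, rt
Reagents that add atoms: none
Why: Heterogeneous, neutral MnO2 oxidation of the benzylic alcohol to the aldehyde does not protonate or decompose the diazoketone.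

**Cycloaddition and endgame (steps 25–31)**

Step 25
Reactants: 34 the ortho-formyl diazoketone of step 24; 12 the ynone of step 7
Product: 36 oxygen-bridged cycloadduct with a 6,9-epoxy-6,9-dihydro-5H-benzo[7]annulen-5-one core (full name in the compound list), via carbonyl ylide 35 (not isolated)
Conditions: Rh2(OAc)4 (2 mol %), 12 (1.5 equiv), CH2Cl2, rt, slow addition of 34
Reagents that add atoms: none
Why: Rh2(OAc)4 releases N2 from 34 and the electrophilic carbenoid carbon (future C6) is captured by a lone pair of the neighbouring aldehyde oxygen in a 6-exo-type attack, which makes the C6–O bond and the transient six-membered 2-benzopyrylium-4-olate 35. This dipole adds through its termini C6 and C9 across the triple bond of 12 in a concerted, suprafacial [3+2] cycloaddition, so C6–C7 and C8–C9 form together and close at once the 2,5-dihydrofuran ring and the seven-membered carbocycle. The closest known reaction type is the rhodium-carbenoid carbonyl ylide cycloaddition of ortho-acyl diazoacetophenones with alkynes, the benzo analogue of 3-oxidopyrylium additions. The two new stereocentres are the bridgeheads C6 and C9, which the one-atom oxygen bridge forces to be cis; the remote flavan centres do not control which face of the planar dipole is attacked, so both bridge diastereomers are expected and both are used because step 26 makes C6 and C9 sp2. The selectivity that matters is the regiochemistry: the enolate-like terminus C6 (next to the C5 oxygen, largest HOMO coefficient) should bond to the unsubstituted electrophilic carbon of the ynone, which puts the acyl group on C8, the sense known for electron-poor dipolarophiles with oxidopyrylium-type ylides. Chemoselectivity rests on slow addition of 34 to catalyst and excess 12, on the fast six-membered carbonyl capture, and on the fact that reversible capture by the weakly basic C4 aryl ether oxygen has no rapid follow-up path under Rh2(OAc)4.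

Step 26
Reactants: 36 the oxygen-bridged cycloadduct
Product: 37 benzotropolone with free C6 hydroxyl and C8 acyl side chain (6-hydroxy-5H-benzo[7]annulen-5-one; full name in the compound list)
Conditions: TsOH·H2O (0.2 equiv), CH2Cl2, 0 °C to rt
Reagents that add atoms: none
Why: Acid-promoted heterolysis of the benzylic C9–O bond (cation stabilised by the para C3 benzyloxy group, whereas C6 lies next to the ketone) followed by loss of the C6 proton is an E1-type ring opening driven by tropolone aromaticity, which leaves the former aldehyde oxygen as the C6 hydroxyl.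

Step 27
Reactants: 37 the benzotropolone of step 26
Product: 38 6-O-benzyl benzotropolone (full name in the compound list)
Conditions: BnBr, i-Pr2NEt, Bu4NI (cat.), MeCN, 40 °C
Reagents that add atoms: benzyl bromide, BrCc1ccccc1
Why: O-alkylation of the acidic tropolone hydroxyl with an amine base can occur only at the C6 oxygen if the benzo ring is to stay aromatic, and it neither cleaves the aryl silyl ether nor epimerises the α-alkoxy ketone.

Step 28
Reactants: 38 the 6-O-benzyl benzotropolone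
Product: 39 (1S,2R) carbinol on C8 (full name in the compound list)
Conditions: Zn(BH4)2, Et2O/CH2Cl2, −40 to −20 °C; NH4Cl (aq)
Reagents that add atoms: none
Why: Chelation-controlled (Cram-chelate) reduction of the α-alkoxymethoxy ketone should give the anti (1S,2R) alcohol, while the vinylogous-ester tropone carbonyl and the gallate ester are not reduced at low temperature.

Step 29
Reactants: 39 the carbinol of step 28
Product: 40 the corresponding ring A phenol (full name in the compound list)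
Conditions: TBAF, AcOH, THF, 0 °C
Reagents that add atoms: none
Why: Buffered fluoride cleavage of the aryl silyl ether frees the phenol needed for ring closure.

Step 30
Reactants: 40 the phenol of step 29
Product: 41 fully protected theaflavin-3-gallate (full name in the compound list)
Conditions: PPh3, DIAD, THF, 0 °C to rt
Reagents that add atoms: none
Why: Intramolecular Mitsunobu etherification with inversion at the carbinol gives (2R) and closes the pyran ring of flavan F 2,3-cis.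

Step 31
Reactants: 41 fully protected theaflavin-3-gallate
Product: 42 theaflavin-3-gallate
Conditions: H2 (1 atm), Pd(OH)2/C, THF/MeOH, rt
Reagents that add atoms: none
Why: Hydrogenolysis removes the ten benzyl ethers and the benzyloxymethyl acetal (whose hemiacetal loses formaldehyde), while the tropolone, the aryl ester and the flavan C2–O bonds are expected to survive these mild conditions, as benzylated catechin gallates do.

**Compound list**

1 | 3,5-bis(benzyloxy)phenol | Oc1cc(OCc2ccccc2)cc(OCc2ccccc2)c1 | starting material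
2 | 1,3-bis(benzyloxy)-5-(methoxymethoxy)benzene | COCOc1cc(OCc2ccccc2)cc(OCc2ccccc2)c1 | intermediate
3 | methyl (R)-glycidate [methyl (2R)-oxirane-2-carboxylate] | COC(=O)[C@H]1CO1 | starting material
4 | [2,4-bis(benzyloxy)-6-(methoxymethoxy)phenyl]lithium (not isolated) | [Li]c1c(OCOC)cc(OCc2ccccc2)cc1OCc1ccccc1 | intermediate
5 | [2,4-bis(benzyloxy)-6-(methoxymethoxy)phenyl]magnesium bromide (not isolated) | Br[Mg]c1c(OCOC)cc(OCc2ccccc2)cc1OCc1ccccc1 | intermediate
6 | methyl (2R)-3-[2,4-bis(benzyloxy)-6-(methoxymethoxy)phenyl]-2-hydroxypropanoate | COC(=O)[C@H](O)Cc1c(OCOC)cc(OCc2ccccc2)cc1OCc1ccccc1 | intermediate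
7 | methyl (2R)-3-[2,4-bis(benzyloxy)-6-hydroxyphenyl]-2-hydroxypropanoate (not isolated) | COC(=O)[C@H](O)Cc1c(O)cc(OCc2ccccc2)cc1OCc1ccccc1 | intermediate
8 | (3R)-5,7-bis(benzyloxy)-3-hydroxychroman-2-one | O=C1Oc2cc(OCc3ccccc3)cc(OCc3ccccc3)c2C[C@H]1O | intermediate
9 | (3R)-5,7-bis(benzyloxy)-3-[(benzyloxy)methoxy]chroman-2-one | O=C1Oc2cc(OCc3ccccc3)cc(OCc3ccccc3)c2C[C@H]1OCOCc1ccccc1 | intermediate
10 | (2R)-3-[2,4-bis(benzyloxy)-6-hydroxyphenyl]-2-[(benzyloxy)methoxy]-N-methoxy-N-methylpropanamide | CON(C)C(=O)[C@H](OCOCc1ccccc1)Cc1c(O)cc(OCc2ccccc2)cc1OCc1ccccc1 | intermediate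
11 | (2R)-3-[2,4-bis(benzyloxy)-6-(tert-butyldimethylsilyloxy)phenyl]-2-[(benzyloxy)methoxy]-N-methoxy-N-methylpropanamide | CON(C)C(=O)[C@H](OCOCc1ccccc1)Cc1c(O[Si](C)(C)C(C)(C)C)cc(OCc2ccccc2)cc1OCc1ccccc1 | intermediate
12 | (4R)-5-[2,4-bis(benzyloxy)-6-(tert-butyldimethylsilyloxy)phenyl]-4-[(benzyloxy)methoxy]pent-1-yn-3-one | C#CC(=O)[C@H](OCOCc1ccccc1)Cc1c(O[Si](C)(C)C(C)(C)C)cc(OCc2ccccc2)cc1OCc1ccccc1 | intermediate
13 | 3,4-dihydroxybenzaldehyde | O=Cc1ccc(O)c(O)c1 | starting material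
14 | 4-(benzyloxy)-3-hydroxybenzaldehyde | O=Cc1ccc(OCc2ccccc2)c(O)c1 | intermediate
15 | 4-(benzyloxy)-2-bromo-3-hydroxybenzaldehyde | O=Cc1ccc(OCc2ccccc2)c(O)c1Br | intermediate
16 | 4-(benzyloxy)-2-bromo-3-hydroxy-6-iodobenzaldehyde | O=Cc1c(I)cc(OCc2ccccc2)c(O)c1Br | intermediate
17 | 3,4-bis(benzyloxy)-2-bromo-6-iodobenzaldehyde | O=Cc1c(I)cc(OCc2ccccc2)c(OCc2ccccc2)c1Br | intermediate
18 | [3,4-bis(benzyloxy)-2-bromo-6-iodophenyl]methanol | OCc1c(I)cc(OCc2ccccc2)c(OCc2ccccc2)c1Br | intermediate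
19 | {[3,4-bis(benzyloxy)-2-bromo-6-iodobenzyl]oxy}triisopropylsilane | CC(C)[Si](OCc1c(I)cc(OCc2ccccc2)c(OCc2ccccc2)c1Br)(C(C)C)C(C)C | intermediate
20 | [4,5-bis(benzyloxy)-3-bromo-2-{[(triisopropylsilyl)oxy]methyl}phenyl]magnesium chloride (not isolated) | Cl[Mg]c1cc(OCc2ccccc2)c(OCc2ccccc2)c(Br)c1CO[Si](C(C)C)(C(C)C)C(C)C | intermediate
21 | (2R)-3-[2,4-bis(benzyloxy)-6-(tert-butyldimethylsilyloxy)phenyl]-1-[4,5-bis(benzyloxy)-3-bromo-2-{[(triisopropylsilyl)oxy]methyl}phenyl]-2-[(benzyloxy)methoxy]propan-1-one | Brc1c(OCc2ccccc2)c(OCc2ccccc2)cc(C(=O)[C@H](OCOCc2ccccc2)Cc2c(O[Si](C)(C)C(C)(C)C)cc(OCc3ccccc3)cc2OCc2ccccc2)c1CO[Si](C(C)C)(C(C)C)C(C)C | intermediate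
22 | (1S,2R)-3-[2,4-bis(benzyloxy)-6-(tert-butyldimethylsilyloxy)phenyl]-1-[4,5-bis(benzyloxy)-3-bromo-2-{[(triisopropylsilyl)oxy]methyl}phenyl]-2-[(benzyloxy)methoxy]propan-1-ol | Brc1c(OCc2ccccc2)c(OCc2ccccc2)cc([C@H](O)[C@H](OCOCc2ccccc2)Cc2c(O[Si](C)(C)C(C)(C)C)cc(OCc3ccccc3)cc2OCc2ccccc2)c1CO[Si](C(C)C)(C(C)C)C(C)C | intermediate
23 | (1S,2R)-3-[2,4-bis(benzyloxy)-6-hydroxyphenyl]-1-[4,5-bis(benzyloxy)-3-bromo-2-{[(triisopropylsilyl)oxy]methyl}phenyl]-2-[(benzyloxy)methoxy]propan-1-ol | Brc1c(OCc2ccccc2)c(OCc2ccccc2)cc([C@H](O)[C@H](OCOCc2ccccc2)Cc2c(O)cc(OCc3ccccc3)cc2OCc2ccccc2)c1CO[Si](C(C)C)(C(C)C)C(C)C | intermediate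
24 | (2R,3R)-5,7-bis(benzyloxy)-3-[(benzyloxy)methoxy]-2-[4,5-bis(benzyloxy)-3-bromo-2-{[(triisopropylsilyl)oxy]methyl}phenyl]chromane | c1ccccc1COCO[C@@H]1Cc2c(OCc3ccccc3)cc(OCc3ccccc3)cc2O[C@@H]1c1cc(OCc2ccccc2)c(OCc2ccccc2)c(Br)c1CO[Si](C(C)C)(C(C)C)C(C)C | intermediate
25 | [2,3-bis(benzyloxy)-5-{(2R,3R)-5,7-bis(benzyloxy)-3-[(benzyloxy)methoxy]chroman-2-yl}-6-{[(triisopropylsilyl)oxy]methyl}phenyl]lithium (not isolated) | c1ccccc1COCO[C@@H]1Cc2c(OCc3ccccc3)cc(OCc3ccccc3)cc2O[C@@H]1c1cc(OCc2ccccc2)c(OCc2ccccc2)c([Li])c1CO[Si](C(C)C)(C(C)C)C(C)C | intermediate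
26 | allyl 2,3-bis(benzyloxy)-5-{(2R,3R)-5,7-bis(benzyloxy)-3-[(benzyloxy)methoxy]chroman-2-yl}-6-{[(triisopropylsilyl)oxy]methyl}benzoate | c1ccccc1COCO[C@@H]1Cc2c(OCc3ccccc3)cc(OCc3ccccc3)cc2O[C@@H]1c1cc(OCc2ccccc2)c(OCc2ccccc2)c(C(=O)OCC=C)c1CO[Si](C(C)C)(C(C)C)C(C)C | intermediate
27 | allyl 2,3-bis(benzyloxy)-5-[(2R,3R)-5,7-bis(benzyloxy)-3-hydroxychroman-2-yl]-6-{[(triisopropylsilyl)oxy]methyl}benzoate | O[C@@H]1Cc2c(OCc3ccccc3)cc(OCc3ccccc3)cc2O[C@@H]1c1cc(OCc2ccccc2)c(OCc2ccccc2)c(C(=O)OCC=C)c1CO[Si](C(C)C)(C(C)C)C(C)C | intermediate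
28 | 3,4,5-tris(benzyloxy)benzoic acid | O=C(O)c1cc(OCc2ccccc2)c(OCc2ccccc2)c(OCc2ccccc2)c1 | starting material
29 | (2R,3R)-2-[3-(allyloxycarbonyl)-4,5-bis(benzyloxy)-2-{[(triisopropylsilyl)oxy]methyl}phenyl]-5,7-bis(benzyloxy)chroman-3-yl 3,4,5-tris(benzyloxy)benzoate | O=C(O[C@@H]1Cc2c(OCc3ccccc3)cc(OCc3ccccc3)cc2O[C@@H]1c1cc(OCc2ccccc2)c(OCc2ccccc2)c(C(=O)OCC=C)c1CO[Si](C(C)C)(C(C)C)C(C)C)c1cc(OCc2ccccc2)c(OCc2ccccc2)c(OCc2ccccc2)c1 | intermediate
30 | 2,3-bis(benzyloxy)-5-[(2R,3R)-5,7-bis(benzyloxy)-3-{[3,4,5-tris(benzyloxy)benzoyl]oxy}chroman-2-yl]-6-{[(triisopropylsilyl)oxy]methyl}benzoic acid | O=C(O[C@@H]1Cc2c(OCc3ccccc3)cc(OCc3ccccc3)cc2O[C@@H]1c1cc(OCc2ccccc2)c(OCc2ccccc2)c(C(=O)O)c1CO[Si](C(C)C)(C(C)C)C(C)C)c1cc(OCc2ccccc2)c(OCc2ccccc2)c(OCc2ccccc2)c1 | intermediate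
31 | the benzoyl chloride of acid 30 (not isolated) | O=C(O[C@@H]1Cc2c(OCc3ccccc3)cc(OCc3ccccc3)cc2O[C@@H]1c1cc(OCc2ccccc2)c(OCc2ccccc2)c(C(=O)Cl)c1CO[Si](C(C)C)(C(C)C)C(C)C)c1cc(OCc2ccccc2)c(OCc2ccccc2)c(OCc2ccccc2)c1 | intermediate
32 | (2R,3R)-5,7-bis(benzyloxy)-2-[4,5-bis(benzyloxy)-3-(2-diazoacetyl)-2-{[(triisopropylsilyl)oxy]methyl}phenyl]chroman-3-yl 3,4,5-tris(benzyloxy)benzoate | O=C(O[C@@H]1Cc2c(OCc3ccccc3)cc(OCc3ccccc3)cc2O[C@@H]1c1cc(OCc2ccccc2)c(OCc2ccccc2)c(C(=O)C=[N+]=[N-])c1CO[Si](C(C)C)(C(C)C)C(C)C)c1cc(OCc2ccccc2)c(OCc2ccccc2)c(OCc2ccccc2)c1 | intermediate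
33 | (2R,3R)-5,7-bis(benzyloxy)-2-[4,5-bis(benzyloxy)-3-(2-diazoacetyl)-2-(hydroxymethyl)phenyl]chroman-3-yl 3,4,5-tris(benzyloxy)benzoate | O=C(O[C@@H]1Cc2c(OCc3ccccc3)cc(OCc3ccccc3)cc2O[C@@H]1c1cc(OCc2ccccc2)c(OCc2ccccc2)c(C(=O)C=[N+]=[N-])c1CO)c1cc(OCc2ccccc2)c(OCc2ccccc2)c(OCc2ccccc2)c1 | intermediate
34 | (2R,3R)-5,7-bis(benzyloxy)-2-[4,5-bis(benzyloxy)-3-(2-diazoacetyl)-2-formylphenyl]chroman-3-yl 3,4,5-tris(benzyloxy)benzoate | O=C(O[C@@H]1Cc2c(OCc3ccccc3)cc(OCc3ccccc3)cc2O[C@@H]1c1cc(OCc2ccccc2)c(OCc2ccccc2)c(C(=O)C=[N+]=[N-])c1C=O)c1cc(OCc2ccccc2)c(OCc2ccccc2)c(OCc2ccccc2)c1 | intermediate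
35 | 5,6-bis(benzyloxy)-8-[(2R,3R)-5,7-bis(benzyloxy)-3-{[3,4,5-tris(benzyloxy)benzoyl]oxy}chroman-2-yl]isochromenylium-4-olate (carbonyl ylide, not isolated) | O=C(O[C@@H]1Cc2c(OCc3ccccc3)cc(OCc3ccccc3)cc2O[C@@H]1c1cc(OCc2ccccc2)c(OCc2ccccc2)c2c([O-])c[o+]cc12)c1cc(OCc2ccccc2)c(OCc2ccccc2)c(OCc2ccccc2)c1 | intermediate
36 | (2R,3R)-5,7-bis(benzyloxy)-2-[3,4-bis(benzyloxy)-8-{(2R)-3-[2,4-bis(benzyloxy)-6-(tert-butyldimethylsilyloxy)phenyl]-2-[(benzyloxy)methoxy]propanoyl}-5-oxo-6,9-dihydro-5H-6,9-epoxybenzo[7]annulen-1-yl]chroman-3-yl 3,4,5-tris(benzyloxy)benzoate (both bridge diastereomers expected, one drawn) | O=C(O[C@@H]1Cc2c(OCc3ccccc3)cc(OCc3ccccc3)cc2O[C@@H]1c1cc(OCc2ccccc2)c(OCc2ccccc2)c2c1[C@H]1O[C@H](C=C1C(=O)[C@H](OCOCc1ccccc1)Cc1c(O[Si](C)(C)C(C)(C)C)cc(OCc3ccccc3)cc1OCc1ccccc1)C2=O)c1cc(OCc2ccccc2)c(OCc2ccccc2)c(OCc2ccccc2)c1 | intermediate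
37 | (2R,3R)-5,7-bis(benzyloxy)-2-[3,4-bis(benzyloxy)-8-{(2R)-3-[2,4-bis(benzyloxy)-6-(tert-butyldimethylsilyloxy)phenyl]-2-[(benzyloxy)methoxy]propanoyl}-6-hydroxy-5-oxo-5H-benzo[7]annulen-1-yl]chroman-3-yl 3,4,5-tris(benzyloxy)benzoate | O=C(O[C@@H]1Cc2c(OCc3ccccc3)cc(OCc3ccccc3)cc2O[C@@H]1c1cc(OCc2ccccc2)c(OCc2ccccc2)c2c(=O)c(O)cc(C(=O)[C@H](OCOCc3ccccc3)Cc3c(O[Si](C)(C)C(C)(C)C)cc(OCc4ccccc4)cc3OCc3ccccc3)cc12)c1cc(OCc2ccccc2)c(OCc2ccccc2)c(OCc2ccccc2)c1 | intermediate
38 | (2R,3R)-5,7-bis(benzyloxy)-2-[3,4,6-tris(benzyloxy)-8-{(2R)-3-[2,4-bis(benzyloxy)-6-(tert-butyldimethylsilyloxy)phenyl]-2-[(benzyloxy)methoxy]propanoyl}-5-oxo-5H-benzo[7]annulen-1-yl]chroman-3-yl 3,4,5-tris(benzyloxy)benzoate | O=C(O[C@@H]1Cc2c(OCc3ccccc3)cc(OCc3ccccc3)cc2O[C@@H]1c1cc(OCc2ccccc2)c(OCc2ccccc2)c2c(=O)c(OCc3ccccc3)cc(C(=O)[C@H](OCOCc3ccccc3)Cc3c(O[Si](C)(C)C(C)(C)C)cc(OCc4ccccc4)cc3OCc3ccccc3)cc12)c1cc(OCc2ccccc2)c(OCc2ccccc2)c(OCc2ccccc2)c1 | intermediate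
39 | (2R,3R)-5,7-bis(benzyloxy)-2-[3,4,6-tris(benzyloxy)-8-{(1S,2R)-3-[2,4-bis(benzyloxy)-6-(tert-butyldimethylsilyloxy)phenyl]-2-[(benzyloxy)methoxy]-1-hydroxypropyl}-5-oxo-5H-benzo[7]annulen-1-yl]chroman-3-yl 3,4,5-tris(benzyloxy)benzoate | O=C(O[C@@H]1Cc2c(OCc3ccccc3)cc(OCc3ccccc3)cc2O[C@@H]1c1cc(OCc2ccccc2)c(OCc2ccccc2)c2c(=O)c(OCc3ccccc3)cc([C@H](O)[C@H](OCOCc3ccccc3)Cc3c(O[Si](C)(C)C(C)(C)C)cc(OCc4ccccc4)cc3OCc3ccccc3)cc12)c1cc(OCc2ccccc2)c(OCc2ccccc2)c(OCc2ccccc2)c1 | intermediate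
40 | (2R,3R)-5,7-bis(benzyloxy)-2-[3,4,6-tris(benzyloxy)-8-{(1S,2R)-3-[2,4-bis(benzyloxy)-6-hydroxyphenyl]-2-[(benzyloxy)methoxy]-1-hydroxypropyl}-5-oxo-5H-benzo[7]annulen-1-yl]chroman-3-yl 3,4,5-tris(benzyloxy)benzoate | O=C(O[C@@H]1Cc2c(OCc3ccccc3)cc(OCc3ccccc3)cc2O[C@@H]1c1cc(OCc2ccccc2)c(OCc2ccccc2)c2c(=O)c(OCc3ccccc3)cc([C@H](O)[C@H](OCOCc3ccccc3)Cc3c(O)cc(OCc4ccccc4)cc3OCc3ccccc3)cc12)c1cc(OCc2ccccc2)c(OCc2ccccc2)c(OCc2ccccc2)c1 | intermediate
41 | (2R,3R)-5,7-bis(benzyloxy)-2-[3,4,6-tris(benzyloxy)-8-{(2R,3R)-5,7-bis(benzyloxy)-3-[(benzyloxy)methoxy]chroman-2-yl}-5-oxo-5H-benzo[7]annulen-1-yl]chroman-3-yl 3,4,5-tris(benzyloxy)benzoate (fully protected theaflavin-3-gallate) | O=C(O[C@@H]1Cc2c(OCc3ccccc3)cc(OCc3ccccc3)cc2O[C@@H]1c1cc(OCc2ccccc2)c(OCc2ccccc2)c2c(=O)c(OCc3ccccc3)cc([C@H]3Oc4cc(OCc5ccccc5)cc(OCc5ccccc5)c4C[C@H]3OCOCc3ccccc3)cc12)c1cc(OCc2ccccc2)c(OCc2ccccc2)c(OCc2ccccc2)c1 | intermediate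
42 | theaflavin-3-gallate | O=C(O[C@@H]1Cc2c(O)cc(O)cc2O[C@@H]1c1cc(O)c(O)c2c(=O)c(O)cc([C@H]3Oc4cc(O)cc(O)c4C[C@H]3O)cc12)c1cc(O)c(O)c(O)c1 | target

**Step count and risks**

Total step count: 31. Longest linear sequence: 24 steps (13 to 42 through steps 8–31; the branch from 1 through steps 1–6 and 14–31 is equally long).

Steps most likely to fail:

1. Step 25. The regiochemistry may leak (the acyl-bearing alkyne carbon bonding to C6 instead of C9), or the terminal ynone may be lost to cyclopropenation or Michael-type side reactions before the ylide is trapped. The fallback sets out from Weinreb amide 11 and diazoketone 34 and comes back at tropolone 37. Amide 11 would be treated with CH2=CHMgBr (THF, 0 °C) to give the vinyl ketone (4R)-5-[2,4-bis(benzyloxy)-6-(tert-butyldimethylsilyloxy)phenyl]-4-[(benzyloxy)methoxy]pent-1-en-3-one F1. Electron-poor alkenes are the best-studied partners of these ylides, and the same Rh2(OAc)4 protocol with 34 should give the saturated oxygen-bridged adduct F2 with the acyl group on C8 (C8 epimers). DBU in CH2Cl2 would then open the bridge by β-elimination of the C9 oxygen (retro-oxa-Michael, the acyl group acidifying C8–H) to the ring-opened ketol F3. Dess–Martin periodinane with NaHCO3 would oxidise the C6 carbinol to the 1,2-dione F4, which enolises to the aromatic tropolone 37.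

2. Step 18. The bromine–lithium exchange at the doubly flanked position may be incomplete, or the aryl anion may be quenched by silyl migration from the neighbouring silyloxymethyl oxygen or by benzylic deprotonation. The fallback sets out from aryl bromide 24 and comes back at allyl ester 26 without any organolithium. TBAF would give the benzylic alcohol F5. Palladium-catalysed carbonylative lactonisation (CO 1 atm, Pd(OAc)2, Xantphos, Et3N, toluene, 90 °C; the acylpalladium is trapped by the neighbouring hydroxyl) would give the phthalide F6. Saponification with LiOH in THF/H2O would give the lithium hydroxy-carboxylate F7. Silylation of both oxygens (TIPSOTf, 2,6-lutidine) would give the silyl ether silyl ester F8, and K2CO3 in MeOH/H2O would cleave only the silyl ester to give the acid F9. O-Allylation (allyl bromide, K2CO3, DMF) would then give 26.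

3. Step 30. The oxyphosphonium ion at the tropone-bearing carbinol may ionise before displacement (loss of inversion, 2,3-trans material) or eliminate. The fallback sets out from alcohol 39 and comes back at 41. Mesylation (MsCl, Et3N, CH2Cl2, −20 °C) with retention would give the mesylate F10. TBAF in THF at 0 °C would then cleave the aryl silyl ether, and the phenoxide so formed would displace the mesylate intramolecularly with inversion (Williamson etherification) to give 41.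

**Further compounds**

F1 | step 25 | (4R)-5-[2,4-bis(benzyloxy)-6-(tert-butyldimethylsilyloxy)phenyl]-4-[(benzyloxy)methoxy]pent-1-en-3-one | C=CC(=O)[C@H](OCOCc1ccccc1)Cc1c(O[Si](C)(C)C(C)(C)C)cc(OCc2ccccc2)cc1OCc1ccccc1
F2 | step 25 | saturated oxygen-bridged adduct, the 7,8-dihydro analogue of 36 (C8 epimers, one bridge diastereomer drawn) | O=C(O[C@@H]1Cc2c(OCc3ccccc3)cc(OCc3ccccc3)cc2O[C@@H]1c1cc(OCc2ccccc2)c(OCc2ccccc2)c2c1[C@H]1O[C@H](CC1C(=O)[C@H](OCOCc1ccccc1)Cc1c(O[Si](C)(C)C(C)(C)C)cc(OCc3ccccc3)cc1OCc1ccccc1)C2=O)c1cc(OCc2ccccc2)c(OCc2ccccc2)c(OCc2ccccc2)c1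
F3 | step 25 | ring-opened ketol, the 6-hydroxy-6,7-dihydro-5H-benzo[7]annulen-5-one analogue of 37 (C6 epimers) | O=C(O[C@@H]1Cc2c(OCc3ccccc3)cc(OCc3ccccc3)cc2O[C@@H]1c1cc(OCc2ccccc2)c(OCc2ccccc2)c2c1C=C(C(=O)[C@H](OCOCc1ccccc1)Cc1c(O[Si](C)(C)C(C)(C)C)cc(OCc3ccccc3)cc1OCc1ccccc1)CC(O)C2=O)c1cc(OCc2ccccc2)c(OCc2ccccc2)c(OCc2ccccc2)c1
F4 | step 25 | 7H-benzo[7]annulene-5,6-dione, the keto tautomer of 37 | O=C(O[C@@H]1Cc2c(OCc3ccccc3)cc(OCc3ccccc3)cc2O[C@@H]1c1cc(OCc2ccccc2)c(OCc2ccccc2)c2c1C=C(C(=O)[C@H](OCOCc1ccccc1)Cc1c(O[Si](C)(C)C(C)(C)C)cc(OCc3ccccc3)cc1OCc1ccccc1)CC(=O)C2=O)c1cc(OCc2ccccc2)c(OCc2ccccc2)c(OCc2ccccc2)c1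
F5 | step 18 | [3,4-bis(benzyloxy)-2-bromo-6-{(2R,3R)-5,7-bis(benzyloxy)-3-[(benzyloxy)methoxy]chroman-2-yl}phenyl]methanol | c1ccccc1COCO[C@@H]1Cc2c(OCc3ccccc3)cc(OCc3ccccc3)cc2O[C@@H]1c1cc(OCc2ccccc2)c(OCc2ccccc2)c(Br)c1CO
F6 | step 18 | 6,7-bis(benzyloxy)-4-{(2R,3R)-5,7-bis(benzyloxy)-3-[(benzyloxy)methoxy]chroman-2-yl}isobenzofuran-1(3H)-one | c1ccccc1COCO[C@@H]1Cc2c(OCc3ccccc3)cc(OCc3ccccc3)cc2O[C@@H]1c1cc(OCc2ccccc2)c(OCc2ccccc2)c2C(=O)OCc12
F7 | step 18 | lithium 2,3-bis(benzyloxy)-5-{(2R,3R)-5,7-bis(benzyloxy)-3-[(benzyloxy)methoxy]chroman-2-yl}-6-(hydroxymethyl)benzoate | [Li+].c1ccccc1COCO[C@@H]1Cc2c(OCc3ccccc3)cc(OCc3ccccc3)cc2O[C@@H]1c1cc(OCc2ccccc2)c(OCc2ccccc2)c(C(=O)[O-])c1CO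
F8 | step 18 | triisopropylsilyl 2,3-bis(benzyloxy)-5-{(2R,3R)-5,7-bis(benzyloxy)-3-[(benzyloxy)methoxy]chroman-2-yl}-6-{[(triisopropylsilyl)oxy]methyl}benzoate | c1ccccc1COCO[C@@H]1Cc2c(OCc3ccccc3)cc(OCc3ccccc3)cc2O[C@@H]1c1cc(OCc2ccccc2)c(OCc2ccccc2)c(C(=O)O[Si](C(C)C)(C(C)C)C(C)C)c1CO[Si](C(C)C)(C(C)C)C(C)C
F9 | step 18 | 2,3-bis(benzyloxy)-5-{(2R,3R)-5,7-bis(benzyloxy)-3-[(benzyloxy)methoxy]chroman-2-yl}-6-{[(triisopropylsilyl)oxy]methyl}benzoic acid | c1ccccc1COCO[C@@H]1Cc2c(OCc3ccccc3)cc(OCc3ccccc3)cc2O[C@@H]1c1cc(OCc2ccccc2)c(OCc2ccccc2)c(C(=O)O)c1CO[Si](C(C)C)(C(C)C)C(C)C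
F10 | step 30 | methanesulfonate of carbinol 39 (1S,2R) | O=C(O[C@@H]1Cc2c(OCc3ccccc3)cc(OCc3ccccc3)cc2O[C@@H]1c1cc(OCc2ccccc2)c(OCc2ccccc2)c2c(=O)c(OCc3ccccc3)cc([C@H](OS(C)(=O)=O)[C@H](OCOCc3ccccc3)Cc3c(O[Si](C)(C)C(C)(C)C)cc(OCc4ccccc4)cc3OCc3ccccc3)cc12)c1cc(OCc2ccccc2)c(OCc2ccccc2)c(OCc2ccccc2)c1
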